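## Retrosynthetic overview

1. Target 24 ⇐ desilylation and methylenation of α-hydroxy ketone 22 ⇐ Weinreb amide 17 + side-chain Grignard reagent 21, whose carbinol centre comes from a Shi epoxidation of 18.
2. Bromochloride 17 ⇐ BCl3 opening, with bromine participation, of a temporary C1–O–C4 bridge (7-oxabicyclo[2.2.1]heptane 16) ⇐ transannular bromoetherification of cyclohexenol 14. This relays the C1 configuration to C3 and C4.
3. Cyclohexene ring (13) ⇐ one-pot double alkylation of the chiral glycolate 6 (temporary butane-2,3-diacetal ring) with (Z)-dibromide 9: C1–C2 first at the allylic terminus, then ring closure by the C1–C6 bond.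
4. Enabling feature: C1 of the cyclohexane is a fully substituted carbinol carbon bonded to the exocyclic C(=CH2) carbon, so O–C1–C is a glycolate when that carbon is carried at the carboxyl level and C1 can act twice as an enolate. Its two ring bonds differ (C1–C2 allylic to the C3=C4 alkene that later carries Br and Cl, C1–C6 homoallylic), and its oxygen lies 1,4 across the ring from C4.
5. Ring order: dioxanone auxiliary (steps 1–3) → carbocycle (step 6) → auxiliary ring removed (step 7) → oxygen bridge made (step 8) and cleaved (step 10).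

Key step: step 6

Assumption: 4-methyl-5,6-dihydro-2H-pyran-2-one (7) and 5-bromo-2-methylpent-2-ene (18) are taken as commercial; ring locants in the text follow the name of 24 (C1 carbinol, C3 CHBr, C4 CClMe).

## Route

Step 1
Reactants: 1 (2S)-3-chloropropane-1,2-diol; 2 butane-2,3-dione
Product: 3 (2S,3S,5S)-5-(chloromethyl)-2,3-dimethoxy-2,3-dimethyl-1,4-dioxane
Conditions: HC(OMe)3, CSA (cat.), MeOH, reflux
Reagents that add atoms: trimethyl orthoformate, COC(OC)OC
Why: Acid-catalysed butane-2,3-diacetal formation under thermodynamic control should place both methoxy groups axial (anomeric effect) and the chloromethyl group equatorial, so the stereocentre of 1 fixes the two new acetal centres as (S,S).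

Step 2
Reactants: 3 (2S,3S,5S)-5-(chloromethyl)-2,3-dimethoxy-2,3-dimethyl-1,4-dioxane
Product: 4 (2S,3S)-2,3-dimethoxy-2,3-dimethyl-5-methylidene-1,4-dioxane
Conditions: KOtBu, THF, 0 °C to reflux
Reagents that add atoms: none
Why: E2 dehydrochlorination of the β-chloro ether should give the exocyclic enol ether; the original carbinol stereocentre is removed while the acetal centres keep its information.

Step 3
Reactants: 4 (2S,3S)-2,3-dimethoxy-2,3-dimethyl-5-methylidene-1,4-dioxane
Product: 6 (5S,6S)-5,6-dimethoxy-5,6-dimethyl-1,4-dioxan-2-one, via spiro ozonide 5 (not isolated)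
Conditions: O3, CH2Cl2, −78 °C; then Me2S, −78 °C to rt
Reagents that add atoms: ozone, [O-][O+]=O
Why: Ozonolysis of the electron-rich 1,1-disubstituted enol ether with reductive work-up should cleave C=CH2 to the lactone carbonyl without touching the diacetal.

Step 4
Reactants: 7 4-methyl-5,6-dihydro-2H-pyran-2-one
Product: 8 (2Z)-3-methylpent-2-ene-1,5-diol
Conditions: iBu2AlH, CH2Cl2, −78 to 0 °C; aq. KNaC4H4O6
Reagents that add atoms: none
Why: 1,2-Reduction of the unsaturated lactone by iBu2AlH should give the allylic diol, and the ring origin of the alkene guarantees the (Z) geometry.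

Step 5
Reactants: 8 (2Z)-3-methylpent-2-ene-1,5-diol
Product: 9 (2Z)-1,5-dibromo-3-methylpent-2-ene
Conditions: CBr4, PPh3, CH2Cl2, −20 to 0 °C
Reagents that add atoms: tetrabromomethane, BrC(Br)(Br)Br
Why: Appel bromination converts both primary alcohols by SN2 at low temperature, which should avoid allylic transposition and Z/E isomerization.

Step 6
Reactants: 6 (5S,6S)-5,6-dimethoxy-5,6-dimethyl-1,4-dioxan-2-one; 9 (2Z)-1,5-dibromo-3-methylpent-2-ene
Product: 13 (2S,3S,6S)-2,3-dimethoxy-2,3,9-trimethyl-1,4-dioxaspiro[5.5]undec-8-en-5-one, via glycolate lithium enolate 10 (not isolated), via monoallylated lactone 11 (not isolated), via bromoalkenyl lithium enolate 12 (not isolated)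
Conditions: LiN(SiMe3)2 (1.05 equiv), THF, −78 °C; 9; then LiN(SiMe3)2 (1.3 equiv), DMPU, −78 to −20 °C
Reagents that add atoms: none
Why: LiN(SiMe3)2 converts 6 into enolate 10, which displaces the allylic bromide of 9 by SN2 to give 11; a second equivalent of base forms enolate 12, whose α-carbon attacks the remaining primary bromide in a 6-(enolexo)-exo-tet closure that forms the C1–C6 bond of the future cyclohexane. The closest known reaction type is the double alkylation of chiral glycine and glycolate enolate equivalents with α,ω-dihalides to give cyclic quaternary α-amino and α-hydroxy acids, together with the sequential dialkylation of butane-2,3-diacetal glycolates. The quaternary carbinol stereocentre is set in the ring-closing event: the axial methoxy group on C5 of the dioxanone, 1,3 to the enolate carbon, shields one face, so the second electrophile enters anti to it and the stereocentre of 11 is erased and rewritten. Because the configuration depends only on which arm is attached last, the rate gap between the allylic and the homoallylic bromide is what turns the facial bias of the auxiliary into the (S) centre. The (Z) geometry of 9, inherited from lactone 7, holds the two termini cis so that the six-membered ring can close. The step needs chemoselectivity between the two bromides, C- over O-alkylation and cyclization over E2, which should be secured by the allylic reactivity, the lithium counter-ion in THF/DMPU and the low temperature.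

Step 7
Reactants: 13 (2S,3S,6S)-2,3-dimethoxy-2,3,9-trimethyl-1,4-dioxaspiro[5.5]undec-8-en-5-one
Product: 14 methyl (1S)-1-hydroxy-4-methylcyclohex-3-ene-1-carboxylate
Conditions: HCl (0.5 M in MeOH), 0 °C to rt
Reagents that add atoms: methanol, CO
Why: Acid-catalysed methanolysis (transesterification and transketalization) should open the lactone and release the diacetal as 2,2,3,3-tetramethoxybutane, leaving the tertiary α-hydroxy ester and its quaternary stereocentre untouched.

Step 8
Reactants: 14 methyl (1S)-1-hydroxy-4-methylcyclohex-3-ene-1-carboxylate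
Product: 15 methyl (1S,3R,4R)-3-bromo-4-methyl-7-oxabicyclo[2.2.1]heptane-1-carboxylate (bromine endo, anti to the oxygen bridge)
Conditions: NBS, CH2Cl2, 0 °C, dark
Reagents that add atoms: N-bromosuccinimide, O=C1CCC(=O)N1Br
Why: Transannular bromoetherification: the bromonium ion on the alkene face anti to the C1 hydroxyl is opened by that hydroxyl at the tertiary carbon (Markovnikov, anti addition), so the C1 stereocentre sets the C4–O bond and, trans to it, the C3–Br bond, while the ester carbonyl on the other ring face is the weaker nucleophile.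

Step 9
Reactants: 15 methyl (1S,3R,4R)-3-bromo-4-methyl-7-oxabicyclo[2.2.1]heptane-1-carboxylate
Product: 16 (1S,3R,4R)-3-bromo-N-methoxy-N,4-dimethyl-7-oxabicyclo[2.2.1]heptane-1-carboxamide
Conditions: MeNH(OMe)·HCl, iPrMgCl, THF, −20 to 0 °C
Reagents that add atoms: N,O-dimethylhydroxylamine hydrochloride, CNOC.Cl
Why: Weinreb amide formation from the bridgehead ester with ClMgN(OMe)Me is placed here because the bicyclic bromo ether carries no base-labile tertiary chloride and its endo bromide cannot undergo SN2.

Step 10
Reactants: 16 (1S,3R,4R)-3-bromo-N-methoxy-N,4-dimethyl-7-oxabicyclo[2.2.1]heptane-1-carboxamide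
Product: 17 (1S,3R,4R)-3-bromo-4-chloro-1-hydroxy-N-methoxy-N,4-dimethylcyclohexane-1-carboxamide
Conditions: BCl3, CH2Cl2, −78 to −30 °C; aq. NaHCO3
Reagents that add atoms: boron trichloride, ClB(Cl)Cl
Why: Boron trichloride cleavage of the strained bridged tertiary ether with neighbouring-group participation: the C4–O bond should ionize with assistance of the antiperiplanar C3 bromine and chloride return to C4 from the face the oxygen left, giving the tertiary chloride with retention (Cl cis to OH, trans to Br), while the acyl group on C1 suppresses ionization at that bridgehead.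

Step 11
Reactants: 18 5-bromo-2-methylpent-2-ene
Product: 19 (3R)-3-(2-bromoethyl)-2,2-dimethyloxirane
Conditions: D-fructose-derived Shi ketone (30 mol %), KHSO5 (as 2KHSO5·KHSO4·K2SO4), K2CO3, Bu4NHSO4 (cat.), MeCN/CH2(OMe)2/aq. Na2B4O7 buffer, 0 °C
Reagents that add atoms: potassium peroxymonosulfate, [K+].[O-]S(=O)(=O)OO
Why: Shi asymmetric epoxidation of the trisubstituted alkene by the chiral dioxirane through a spiro transition state should set the (R) configuration at the secondary epoxide carbon.

Step 12
Reactants: 19 (3R)-3-(2-bromoethyl)-2,2-dimethyloxirane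
Product: 20 {[(3R)-5-bromo-2-methylpent-1-en-3-yl]oxy}(tert-butyl)dimethylsilane
Conditions: TBSOTf, DBU, toluene, −78 to 0 °C
Reagents that add atoms: tert-butyldimethylsilyl trifluoromethanesulfonate, CC(C)(C)[Si](C)(C)OS(=O)(=O)C(F)(F)F
Why: Silyl triflate/amidine isomerization of an epoxide to an allylic silyl ether: opening at the tertiary carbon and loss of a methyl proton should give the isopropenyl group while the C–O bond of the stereocentre is never broken.

Step 13
Reactants: 17 (1S,3R,4R)-3-bromo-4-chloro-1-hydroxy-N-methoxy-N,4-dimethylcyclohexane-1-carboxamide; 20 {[(3R)-5-bromo-2-methylpent-1-en-3-yl]oxy}(tert-butyl)dimethylsilane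
Product: 22 (4R)-1-[(1S,3R,4R)-3-bromo-4-chloro-1-hydroxy-4-methylcyclohexyl]-4-[(tert-butyldimethylsilyl)oxy]-5-methylhex-5-en-1-one, via Grignard reagent 21 (not isolated)
Conditions: 20, Mg, THF, rt; then 17 (0.33 equiv), THF, −40 to 0 °C; aq. NH4Cl
Reagents that add atoms: none
Why: Weinreb ketone synthesis: one equivalent of 21 deprotonates the tertiary alcohol and a second adds to the amide to give a chelated tetrahedral intermediate that releases the ketone only on work-up, with no stereocentre involved.

Step 14
Reactants: 22 (4R)-1-[(1S,3R,4R)-3-bromo-4-chloro-1-hydroxy-4-methylcyclohexyl]-4-[(tert-butyldimethylsilyl)oxy]-5-methylhex-5-en-1-one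
Product: 23 (1S,3R,4R)-3-bromo-1-[(5R)-5-[(tert-butyldimethylsilyl)oxy]-6-methylhepta-1,6-dien-2-yl]-4-chloro-4-methylcyclohexan-1-ol
Conditions: Cp2Ti(μ-Cl)(μ-CH2)AlMe2 (3 equiv), pyridine, THF, −40 to 0 °C; aq. NaHCO3
Reagents that add atoms: Tebbe reagent Cp2Ti(μ-Cl)(μ-CH2)AlMe2, C[Al-]1(C)C[Ti]([Cl+]1)(C1C=CC=C1)C1C=CC=C1
Why: Tebbe methylenation: Cp2Ti=CH2, released from the reagent by pyridine, should add to the hindered α-hydroxy ketone as an oxatitanacyclobutane that collapses to the 1,1-disubstituted alkene under non-basic conditions that spare the tertiary chloride and the secondary bromide, one extra equivalent being taken up reversibly by the free tertiary hydroxyl.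

Step 15
Reactants: 23 (1S,3R,4R)-3-bromo-1-[(5R)-5-[(tert-butyldimethylsilyl)oxy]-6-methylhepta-1,6-dien-2-yl]-4-chloro-4-methylcyclohexan-1-ol
Product: 24 (1S,3R,4R)-3-bromo-4-chloro-1-[(5R)-5-hydroxy-6-methylhepta-1,6-dien-2-yl]-4-methylcyclohexan-1-ol
Conditions: Bu4NF, AcOH, THF, 0 °C to rt
Reagents that add atoms: none
Why: Buffered fluoride desilylation should remove the silyl ether without base-induced loss of HCl or HBr and without ionizing the tertiary allylic alcohol.

## Compound list

1 | (2S)-3-chloropropane-1,2-diol | OC[C@H](O)CCl | starting material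
2 | butane-2,3-dione | CC(=O)C(C)=O | starting material
3 | (2S,3S,5S)-5-(chloromethyl)-2,3-dimethoxy-2,3-dimethyl-1,4-dioxane | ClC[C@@H]1CO[C@](C)(OC)[C@@](C)(OC)O1 | intermediate
4 | (2S,3S)-2,3-dimethoxy-2,3-dimethyl-5-methylidene-1,4-dioxane | C=C1CO[C@](C)(OC)[C@@](C)(OC)O1 | intermediate
5 | spiro ozonide, formed in the flask: (7S,8S)-7,8-dimethoxy-7,8-dimethyl-1,2,4,6,9-pentaoxaspiro[4.5]decane, both epimers at the spiro carbon | C1OC2(CO[C@](C)(OC)[C@@](C)(OC)O2)OO1 | intermediate
6 | (5S,6S)-5,6-dimethoxy-5,6-dimethyl-1,4-dioxan-2-one | O=C1CO[C@](C)(OC)[C@@](C)(OC)O1 | intermediate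
7 | 4-methyl-5,6-dihydro-2H-pyran-2-one | CC1=CC(=O)OCC1 | starting material
8 | (2Z)-3-methylpent-2-ene-1,5-diol | OC/C=C(/C)CCO | intermediate
9 | (2Z)-1,5-dibromo-3-methylpent-2-ene | BrC/C=C(/C)CCBr | intermediate
10 | glycolate lithium enolate, formed in the flask: lithium (5S,6S)-5,6-dimethoxy-5,6-dimethyl-5,6-dihydro-1,4-dioxin-2-olate | [Li]OC1=CO[C@](C)(OC)[C@@](C)(OC)O1 | intermediate
11 | monoallylated lactone, formed in the flask: (3R,5S,6S)-3-[(2Z)-5-bromo-3-methylpent-2-en-1-yl]-5,6-dimethoxy-5,6-dimethyl-1,4-dioxan-2-one | O=C1[C@@H](C/C=C(/C)CCBr)O[C@](C)(OC)[C@@](C)(OC)O1 | intermediate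
12 | bromoalkenyl lithium enolate, formed in the flask: lithium (5S,6S)-3-[(2Z)-5-bromo-3-methylpent-2-en-1-yl]-5,6-dimethoxy-5,6-dimethyl-5,6-dihydro-1,4-dioxin-2-olate | [Li]OC1=C(C/C=C(/C)CCBr)O[C@](C)(OC)[C@@](C)(OC)O1 | intermediate
13 | (2S,3S,6S)-2,3-dimethoxy-2,3,9-trimethyl-1,4-dioxaspiro[5.5]undec-8-en-5-one | O=C1[C@]2(CC=C(C)CC2)O[C@](C)(OC)[C@@](C)(OC)O1 | intermediate
14 | methyl (1S)-1-hydroxy-4-methylcyclohex-3-ene-1-carboxylate | COC(=O)[C@@]1(O)CC=C(C)CC1 | intermediate
15 | methyl (1S,3R,4R)-3-bromo-4-methyl-7-oxabicyclo[2.2.1]heptane-1-carboxylate | COC(=O)[C@@]12CC[C@@](C)(O1)[C@H](Br)C2 | intermediate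
16 | (1S,3R,4R)-3-bromo-N-methoxy-N,4-dimethyl-7-oxabicyclo[2.2.1]heptane-1-carboxamide | CON(C)C(=O)[C@@]12CC[C@@](C)(O1)[C@H](Br)C2 | intermediate
17 | (1S,3R,4R)-3-bromo-4-chloro-1-hydroxy-N-methoxy-N,4-dimethylcyclohexane-1-carboxamide | CON(C)C(=O)[C@]1(O)CC[C@@](C)(Cl)[C@H](Br)C1 | intermediate
18 | 5-bromo-2-methylpent-2-ene | CC(C)=CCCBr | starting material
19 | (3R)-3-(2-bromoethyl)-2,2-dimethyloxirane | CC1(C)O[C@@H]1CCBr | intermediate
20 | {[(3R)-5-bromo-2-methylpent-1-en-3-yl]oxy}(tert-butyl)dimethylsilane | C=C(C)[C@H](O[Si](C)(C)C(C)(C)C)CCBr | intermediate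
21 | Grignard reagent, formed in the flask: bromo{(3R)-3-[(tert-butyldimethylsilyl)oxy]-4-methylpent-4-en-1-yl}magnesium | C=C(C)[C@H](O[Si](C)(C)C(C)(C)C)CC[Mg]Br | intermediate
22 | (4R)-1-[(1S,3R,4R)-3-bromo-4-chloro-1-hydroxy-4-methylcyclohexyl]-4-[(tert-butyldimethylsilyl)oxy]-5-methylhex-5-en-1-one | C=C(C)[C@H](O[Si](C)(C)C(C)(C)C)CCC(=O)[C@]1(O)CC[C@@](C)(Cl)[C@H](Br)C1 | intermediate
23 | (1S,3R,4R)-3-bromo-1-[(5R)-5-[(tert-butyldimethylsilyl)oxy]-6-methylhepta-1,6-dien-2-yl]-4-chloro-4-methylcyclohexan-1-ol | C=C(C)[C@H](O[Si](C)(C)C(C)(C)C)CCC(=C)[C@]1(O)CC[C@@](C)(Cl)[C@H](Br)C1 | intermediate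
24 | (1S,3R,4R)-3-bromo-4-chloro-1-[(5R)-5-hydroxy-6-methylhepta-1,6-dien-2-yl]-4-methylcyclohexan-1-ol | C=C(C)[C@H](O)CCC(=C)[C@]1(O)CC[C@@](C)(Cl)[C@H](Br)C1 | target

## Step count and risks

Total step count: 15. Longest linear sequence: 11 steps (1, 2, 3, 6, 7, 8, 9, 10, 13, 14, 15).

Steps most likely to fail, riskiest first:

Step 10. After ionization of the bridging C–O bond, loss of a proton to an alkene, chloride attack at the secondary carbon, or Lewis-acid-induced halide scrambling could compete with return of chloride to the tertiary carbon. The fallback sets out from 14 and comes back at 17, and it replaces ether formation and cleavage by chloride delivery tethered through the C1 oxygen. Compound 14 would be treated with ClTi(OiPr)3 to convert the tertiary hydroxyl into its ROTi(OiPr)2Cl alkoxide and then with NBS in CH2Cl2 at −20 °C. The bromonium ion anti to the Ti–O bond should be opened at the tertiary carbon by chloride from the same ROTi(OiPr)2Cl unit, giving methyl (1S,3R,4R)-3-bromo-4-chloro-1-hydroxy-4-methylcyclohexane-1-carboxylate F1. F1 would then be amidated with MeNH(OMe)·HCl and iPrMgCl at −20 °C to give 17.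

Step 6. The second alkylation by the unactivated primary bromide may be slow at temperatures the lactone enolate tolerates, so that E2 loss of HBr to a diene or intermolecular alkylation takes over. The fallback sets out from 6 and 9 and comes back at 13 by a stepwise sequence. The reaction would be stopped after the first alkylation and 11 isolated. Finkelstein exchange (NaI, acetone) would give (3R,5S,6S)-3-[(2Z)-5-iodo-3-methylpent-2-en-1-yl]-5,6-dimethoxy-5,6-dimethyl-1,4-dioxan-2-one F2. F2 would be cyclized at high dilution with KN(SiMe3)2 (THF, −78 to −40 °C) to 13.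

Step 13. Addition to the hindered amide next to the ROMgBr alkoxide may be slow enough that base-mediated loss of HCl or HBr competes. The fallback sets out from 17 and 21 and comes back at 22 by changing the acyl substitution into an aldehyde addition followed by oxidation. Compound 17 would be reduced with iBu2AlH at −78 °C to (1S,3R,4R)-3-bromo-4-chloro-1-hydroxy-4-methylcyclohexane-1-carbaldehyde F3. Addition of 21 at −78 °C should give (1S,3R,4R)-3-bromo-1-[(4R)-4-[(tert-butyldimethylsilyl)oxy]-1-hydroxy-5-methylhex-5-en-1-yl]-4-chloro-4-methylcyclohexan-1-ol F4 as a mixture of carbinol epimers. Parikh–Doering oxidation (SO3·pyridine, DMSO, iPr2NEt) of the secondary alcohol would give 22.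

Further compounds

F1 | step 10 | methyl (1S,3R,4R)-3-bromo-4-chloro-1-hydroxy-4-methylcyclohexane-1-carboxylate | COC(=O)[C@]1(O)CC[C@@](C)(Cl)[C@H](Br)C1
F2 | step 6 | (3R,5S,6S)-3-[(2Z)-5-iodo-3-methylpent-2-en-1-yl]-5,6-dimethoxy-5,6-dimethyl-1,4-dioxan-2-one | O=C1[C@@H](C/C=C(/C)CCI)O[C@](C)(OC)[C@@](C)(OC)O1
F3 | step 13 | (1S,3R,4R)-3-bromo-4-chloro-1-hydroxy-4-methylcyclohexane-1-carbaldehyde | O=C[C@]1(O)CC[C@@](C)(Cl)[C@H](Br)C1
F4 | step 13 | (1S,3R,4R)-3-bromo-1-[(4R)-4-[(tert-butyldimethylsilyl)oxy]-1-hydroxy-5-methylhex-5-en-1-yl]-4-chloro-4-methylcyclohexan-1-ol | C=C(C)[C@H](O[Si](C)(C)C(C)(C)C)CCC(O)[C@]1(O)CC[C@@](C)(Cl)[C@H](Br)C1
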